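**Retrosynthetic overview**

- The route rests on the benzene ring: O on C2', Br on C3' and C5', H on C4' and C6', pyrrol-2-yl on C1'. The run C3'–C6' (Br/H/Br/H) is C3–C6 of 3,5-dibromo-2-pyrone; C2' and C1' are the two carbons of a pyrrolyl ynol ether.
- Last: the three pyrrole C–Br bonds (C3, C4, C5) are made by electrophilic bromination after O–H and N–H are unmasked.
- Key: the benzene ring, the only ring made, is closed by [4+2] cycloaddition of the dibromopyrone with 1-tosyl-2-(silyloxyethynyl)pyrrole (bonds C2'–C3' and C1'–C6'), then CO2 extrusion. The pyrrole ring is bought.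
- The siloxyalkyne comes from the terminal alkyne (acetylide → ynolate → O-silylation), which comes from N-tosylpyrrole-2-carboxaldehyde by one-carbon homologation. The dibromopyrone comes from coumalic acid.

Key step: step 5

Remark: the target has no stereocentre and no configurationally stable axis, so it is achiral and no stereocontrol is needed anywhere.

**Step 1**
Reactants: 1 pyrrole-2-carboxaldehyde; 2 p-toluenesulfonyl chloride
Product: 3 1-tosylpyrrole-2-carboxaldehyde
Conditions: TsCl, Et3N, DMAP (cat.), CH2Cl2, 0 °C → rt
Reagents that add atoms: p-toluenesulfonyl chloride, Cc1ccc(cc1)S(Cl)(=O)=O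
Why: DMAP-catalysed N-sulfonylation of the formyl-acidified pyrrole N–H; the sulfonyl group is kept until step 6 so that the pyrrole ring stays electron-poor.

**Step 2**
Reactants: 3 1-tosylpyrrole-2-carboxaldehyde; 4 (trimethylsilyl)diazomethane
Product: 7 2-ethynyl-1-tosylpyrrole, via lithium alkoxide adduct 5 (not isolated), via diazoalkene 6 (not isolated)
Conditions: TMSCHN2 (1.3 equiv), LDA (1.2 equiv), THF, −78 °C; then 3, −78 °C → rt; H2O quench
Reagents that add atoms: (trimethylsilyl)diazomethane, C[Si](C)(C)C=[N+]=[N-]
Why: Colvin rearrangement: lithiated TMS-diazomethane adds to the aldehyde to give adduct 5 (racemic), Peterson elimination of lithium trimethylsilanolate gives diazoalkene 6, and loss of N2 with 1,2-hydrogen shift gives the terminal alkyne, under cold, alkoxide-free conditions that should spare the N–S bond.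

**Step 3**
Reactants: 7 2-ethynyl-1-tosylpyrrole; 8 tert-butyl hydroperoxide; 9 triisopropylsilyl triflate
Product: 12 1-tosyl-2-[(triisopropylsilyloxy)ethynyl]pyrrole, via lithium acetylide 10 (not isolated), via lithium ynolate 11 (not isolated)
Conditions: LiHMDS, THF, −78 °C; t-BuOOLi (from anhydrous t-BuOOH, LiHMDS, THF, −78 °C), −78 → 0 °C; TIPSOTf, −78 → 0 °C
Reagents that add atoms: tert-butyl hydroperoxide, CC(C)(C)OO; triisopropylsilyl triflate, CC(C)[Si](OS(=O)(=O)C(F)(F)F)(C(C)C)C(C)C
Why: Acetylide oxygenation followed by ynolate O-silylation: the lithium acetylide attacks the terminal oxygen of lithium tert-butyl peroxide (tert-butoxide leaves) to give the lithium ynolate, which the bulky, hard silyl triflate should capture on oxygen; LiHMDS does both deprotonations, so no alkyllithium meets the sulfonamide.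

**Step 4**
Reactants: 13 coumalic acid; 14 N-bromosuccinimide
Product: 16 3,5-dibromo-2H-pyran-2-one, via 5-bromo-2-pyrone 15 (not isolated)
Conditions: NBS (2.5 equiv), LiOAc (cat.), MeCN–H2O, rt
Reagents that add atoms: N-bromosuccinimide, O=C1CCC(=O)N1Br
Why: Hunsdiecker-type bromodecarboxylation: electrophilic bromine adds at the enol-ether-like C5, CO2 is lost to give 5-bromo-2-pyrone, and a second equivalent brominates C3, the other nucleophilic position of a 2-pyrone.

**Step 5**
Reactants: 12 1-tosyl-2-[(triisopropylsilyloxy)ethynyl]pyrrole; 16 3,5-dibromo-2H-pyran-2-one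
Product: 18 2-(3,5-dibromo-2-triisopropylsilyloxyphenyl)-1-tosylpyrrole, via bicyclic lactone 17 (not isolated)
Conditions: PhMe, 90 °C, sealed tube (12 in slight excess)
Reagents that add atoms: none
Why: The electron-poor pyrone (lactone carbonyl plus two bromines) and the strongly polarised ynol ether should combine in an inverse-electron-demand [4+2] cycloaddition, concerted but highly asynchronous, in which the nucleophilic pyrrolyl-bearing alkyne carbon bonds to pyrone C6 (C1'–C6') and the oxygen-bearing carbon to C3–Br (C2'–C3'), giving the 2-oxabicyclo[2.2.2]octadienone 17. Because the dienophile is an alkyne, 17 is a cyclohexadiene bridged by –C(=O)O– and loses CO2 by retro-[4+2] at the reaction temperature, so the arene forms at the correct oxidation level without an oxidant or an elimination. The closest known chemistry is the 2-pyrone/alkyne Diels–Alder–decarboxylation benzannulation with donor alkynes, and the cycloadditions of 3,5-dibromo-2-pyrone with enol ethers, which place the donor-bearing carbon next to C3 in the same way. The benzene ring is the only ring closed, by intermolecular two-bond [4+2] annulation and then CO2 extrusion; no stereocentre is created in 18, and the racemic bridgeheads of 17 are erased on aromatisation. The only selectivity needed is regiochemical: the oxygen lone pair makes the β-carbon of the ynol ether the nucleophilic terminus, and C6 is the end of the pyrone's vinylogous acceptor system. The N-sulfonyl group keeps the pyrrole from competing as a nucleophile, and the triisopropylsilyl group is bulky enough to resist 1,3-silyl shift to a silylketene at this temperature.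

**Step 6**
Reactants: 18 2-(3,5-dibromo-2-triisopropylsilyloxyphenyl)-1-tosylpyrrole
Product: 20 2,4-dibromo-6-(1H-pyrrol-2-yl)phenol, via N-tosyl potassium phenoxide 19 (not isolated)
Conditions: KOH (excess), MeOH–THF–H2O, 60 °C, Ar; then aq. HCl to pH 5
Reagents that add atoms: none
Why: Base hydrolysis: hydroxide attacks silicon of the aryl silyl ether (an acidic dibromophenoxide leaves) and then the sulfonyl sulfur (pyrrolide leaves; a sulfonyl group that migrates to the neighbouring phenoxide oxygen is hydrolysed under the same conditions), while the aryl bromides are inert.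

**Step 7**
Reactants: 20 2,4-dibromo-6-(1H-pyrrol-2-yl)phenol; 14 N-bromosuccinimide
Product: 23 pentabromopseudilin [2,4-dibromo-6-(3,4,5-tribromo-1H-pyrrol-2-yl)phenol], via 5-bromopyrrole 21 (not isolated), via 4,5-dibromopyrrole 22 (not isolated)
Conditions: NBS (3.0 equiv), THF, −78 → 0 °C, dark
Reagents that add atoms: N-bromosuccinimide, O=C1CCC(=O)N1Br
Why: Electrophilic aromatic bromination: the free pyrrole is far more nucleophilic than the phenol ring, whose ortho and para positions are all occupied, so three equivalents of NBS should fill pyrrole C5, C4 and C3 only (the order of the two β-brominations does not change the outcome).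

**Compound list**

1 | pyrrole-2-carboxaldehyde | O=Cc1ccc[nH]1 | starting material
2 | p-toluenesulfonyl chloride | Cc1ccc(cc1)S(Cl)(=O)=O | starting material
3 | 1-tosylpyrrole-2-carboxaldehyde | O=Cc1cccn1S(=O)(=O)c1ccc(C)cc1 | intermediate
4 | (trimethylsilyl)diazomethane | C[Si](C)(C)C=[N+]=[N-] | starting material
5 | lithium 2-diazo-1-(1-tosylpyrrol-2-yl)-2-(trimethylsilyl)ethanolate (racemic) | [Li]OC(c1cccn1S(=O)(=O)c1ccc(C)cc1)C(=[N+]=[N-])[Si](C)(C)C | intermediate (not isolated)
6 | 2-(2-diazoethenyl)-1-tosylpyrrole | [N-]=[N+]=C=Cc1cccn1S(=O)(=O)c1ccc(C)cc1 | intermediate (not isolated)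
7 | 2-ethynyl-1-tosylpyrrole | C#Cc1cccn1S(=O)(=O)c1ccc(C)cc1 | intermediate
8 | tert-butyl hydroperoxide | CC(C)(C)OO | starting material
9 | triisopropylsilyl triflate | CC(C)[Si](OS(=O)(=O)C(F)(F)F)(C(C)C)C(C)C | starting material
10 | lithium (1-tosylpyrrol-2-yl)acetylide | [Li]C#Cc1cccn1S(=O)(=O)c1ccc(C)cc1 | intermediate (not isolated)
11 | lithium 2-(1-tosylpyrrol-2-yl)ethynolate | [Li]OC#Cc1cccn1S(=O)(=O)c1ccc(C)cc1 | intermediate (not isolated)
12 | 1-tosyl-2-[(triisopropylsilyloxy)ethynyl]pyrrole | Cc1ccc(cc1)S(=O)(=O)n1cccc1C#CO[Si](C(C)C)(C(C)C)C(C)C | intermediate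
13 | coumalic acid | OC(=O)c1ccc(=O)oc1 | starting material
14 | N-bromosuccinimide | O=C1CCC(=O)N1Br | starting material
15 | 5-bromo-2H-pyran-2-one | O=c1ccc(Br)co1 | intermediate (not isolated)
16 | 3,5-dibromo-2H-pyran-2-one | O=c1occ(Br)cc1Br | intermediate
17 | 4,7-dibromo-5-(triisopropylsilyloxy)-6-(1-tosylpyrrol-2-yl)-2-oxabicyclo[2.2.2]octa-5,7-dien-3-one (racemic) | O=C1OC2C(Br)=CC1(Br)C(O[Si](C(C)C)(C(C)C)C(C)C)=C2c1cccn1S(=O)(=O)c1ccc(C)cc1 | intermediate (not isolated)
18 | 2-(3,5-dibromo-2-triisopropylsilyloxyphenyl)-1-tosylpyrrole | Cc1ccc(cc1)S(=O)(=O)n1cccc1-c1cc(Br)cc(Br)c1O[Si](C(C)C)(C(C)C)C(C)C | intermediate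
19 | potassium 2,4-dibromo-6-(1-tosylpyrrol-2-yl)phenoxide | [K+].[O-]c1c(Br)cc(Br)cc1-c1cccn1S(=O)(=O)c1ccc(C)cc1 | intermediate (not isolated)
20 | 2,4-dibromo-6-(1H-pyrrol-2-yl)phenol | Oc1c(Br)cc(Br)cc1-c1ccc[nH]1 | intermediate
21 | 2,4-dibromo-6-(5-bromo-1H-pyrrol-2-yl)phenol | Oc1c(Br)cc(Br)cc1-c1ccc(Br)[nH]1 | intermediate (not isolated)
22 | 2,4-dibromo-6-(4,5-dibromo-1H-pyrrol-2-yl)phenol | Oc1c(Br)cc(Br)cc1-c1cc(Br)c(Br)[nH]1 | intermediate (not isolated)
23 | pentabromopseudilin | Oc1c(Br)cc(Br)cc1-c1[nH]c(Br)c(Br)c1Br | target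

**Step count**

Total: 7 steps. Longest linear sequence: 6 steps (1, 2, 3, 5, 6, 7); step 4 is a one-step side branch.

**Steps most likely to fail**

Step 5 (key cycloaddition). The siloxyalkyne may be lost before it cycloadds, by silyl migration to a silylketene or by protodesilylation from traces of HBr. A stepwise zwitterionic addition may collapse to [2+2] or open-chain products. Regiocontrol may erode, because the heteroaryl group on the alkyne opposes the directing effect of the oxygen. Fallback: make the aryl–pyrrole bond by cross-coupling. This fallback does not branch from an intermediate of the route; it sets out from commercial 2,4-dibromophenol and 1-Boc-pyrrole-2-boronic acid and comes back at 20. ortho-Iodination (NIS, cat. TsOH, MeCN) should give 2,4-dibromo-6-iodophenol F1. Suzuki–Miyaura coupling at the C–I bond (Pd(PPh3)4, aq. Na2CO3, DME, 70 °C; oxidative addition into C–I is much faster than into C–Br) should give tert-butyl 2-(3,5-dibromo-2-hydroxyphenyl)-1H-pyrrole-1-carboxylate F2. NaOMe in MeOH then removes the Boc group, from nitrogen or from oxygen if it has migrated, to give 20, which continues with step 7.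

Step 3 (ynolate formation and silylation). Oxygen transfer from the peroxide to an acetylide deactivated by the sulfonylpyrrole may be slow, and tert-butoxide or peroxide anions may cleave the N–S bond during the warming period. Fallback: generate the same ynolate without peroxide. It sets out from 7 and comes back at 11. [Hydroxy(tosyloxy)iodo]benzene in CH2Cl2 should convert 7 into phenyl[(1-tosylpyrrol-2-yl)ethynyl]iodonium tosylate F3. Catalytic CuOTf in MeCN should collapse this to (1-tosylpyrrol-2-yl)ethynyl 4-methylbenzenesulfonate F4. One equivalent of MeLi at −78 °C attacks the sulfonate sulfur and releases ynolate 11, which is silylated with TIPSOTf as in step 3 to give 12.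

Step 2 (homologation). The lithiated diazo reagent or residual amide base may attack the sulfonyl sulfur, or the Peterson elimination of the adduct may stall. Fallback: Corey–Fuchs homologation. It sets out from 3 and comes back at 7. CBr4 and PPh3 in CH2Cl2 at 0 °C should give 2-(2,2-dibromovinyl)-1-tosylpyrrole F5. n-BuLi (2.1 equiv) in THF at −78 °C then effects Br–Li exchange and Fritsch–Buttenberg–Wiechell rearrangement to acetylide 10, which is protonated with aq. NH4Cl to give 7.

**Further compounds**

F1 | step 5 | 2,4-dibromo-6-iodophenol | Oc1c(I)cc(Br)cc1Br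
F2 | step 5 | tert-butyl 2-(3,5-dibromo-2-hydroxyphenyl)-1H-pyrrole-1-carboxylate | CC(C)(C)OC(=O)n1cccc1-c1cc(Br)cc(Br)c1O
F3 | step 3 | phenyl[(1-tosylpyrrol-2-yl)ethynyl]iodonium tosylate | Cc1ccc(cc1)S(=O)(=O)n1cccc1C#C[I+]c1ccccc1.Cc1ccc(cc1)S(=O)(=O)[O-]
F4 | step 3 | (1-tosylpyrrol-2-yl)ethynyl 4-methylbenzenesulfonate | Cc1ccc(cc1)S(=O)(=O)OC#Cc1cccn1S(=O)(=O)c1ccc(C)cc1
F5 | step 2 | 2-(2,2-dibromovinyl)-1-tosylpyrrole | BrC(Br)=Cc1cccn1S(=O)(=O)c1ccc(C)cc1
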